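(The readings were generated by integration for an exercise, noise included.)

The ratio to watch in this flask is the side share s, which is side product over the sum of side product, target and isomer of the product (a selectivity, counted by substrate). It reads 0.589 at the last west reading, 2.50 min, and each reading in it carries a scatter of 0.5 percentage points.

- west: substrate 24 mM; reagent 1 equiv; free catalyst 1.8 mol%; second catalyst 0.075 mol%; added ligand 0.29 mM; run made earlier
- flask: substrate 24 mM; reagent 1.00 equiv; free catalyst 1.8 mol%; second catalyst 0.05 mol%; added ligand 0.29 mM; time 25 min

west run (percent of the substrate charged)

| time / min | open intermediate / % | substrate / % | isomer of the product / % | side product / % | target / % |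
|---|---|---|---|---|---|
| 0.200 | 0.8 | 98.6 | 0.8 | 0 | 0.7 |
| 0.333 | 2.1 | 96.8 | 0.4 | 0 | 0.3 |
| 0.500 | 3.5 | 95.9 | 0.2 | 1.3 | 0.4 |
| 0.667 | 4.9 | 94.1 | 0 | 0.9 | 0.4 |
| 1.00 | 5.9 | 90.9 | 0 | 1.8 | 0.7 |
| 1.50 | 6.8 | 86.5 | 0 | 3.3 | 2.7 |
| 2.50 | 9.3 | 79.4 | 1.1 | 7.3 | 4.0 |

(scatter of a reading: 0.5 percentage points)

- a species is counted by the substrate in it: one side product counts as two
- the earlier runs were read with a standard deviation of 0.5 percentage points
- no earlier run changes the charge of second catalyst; that part of a forecast is a guess

- the species that holds most of what was charged as substrate, at 25 min (target / side product / open intermediate / substrate / isomer of the product)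
- the largest share itself, whichever of these holds it, in percent of the substrate charged

I build the flask up in steps. I begin with the main step by itself, letting substrate fall first order with a rate constant k read from the last west reading:

k = 0.0923 /min, so substrate left at 25 min = 9.96%

Next I add the open intermediate, which stood at 9.3% at that reading, and I take that much out of the products:

products = 80.7%

Last I add the split:

side product = s × products = 47.5%

That is more than the substrate left and more than target and isomer of the product together, so I answer side product. But carrying s from 0.075 mol% of second catalyst to 0.05 mol% is a guess, because no earlier run changes that charge.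

The forecast says side product at 45%, within 32% to 60%: "Side product most likely holds the largest share". Its figure lies below my reckoning.

The flask gives side product at 48.9%, with target at 21.3%.

    substrate + free catalyst ⇌ free catalyst + open intermediate (K = 0.560, k = 280 /M/min)
    second catalyst + open intermediate ⇌ catalyst intermediate (K = 1900 /M, k = 38000 /M/min)
    reagent + catalyst intermediate → second catalyst + target (k = 2800 /M/min)
    substrate + open intermediate → side product (k = 12.0 /M/min)
    target ⇌ isomer of the product (K = 0.550, k = 0.280 /min)
    free catalyst + added ligand ⇌ idle complex, settled at all times (K = 2100 /M)

Up to 2.50 min this flask built open intermediate to 10.0%, with 51.8% of the second catalyst held as catalyst intermediate, while s stood at 0.718. By 25.0 min substrate was down to 14.9%, open intermediate to 3.80%, catalyst intermediate to 34.7% and s to 0.602, against the carried 0.589, which was read in the west run at 0.075 mol% of second catalyst. The neighbour charged with 0.12 mol% of second catalyst, read at the same time, has s at 0.376, and there the answer changes: target holds 34.7%, more than side product at 32.1%.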